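The target is read as an oxidised para-quinol. C1, the quaternary oxirane carbon of the carbocycle that carries C7, is the carbinol carbon of a 4-hydroxycyclohexa-2,5-dienone whose two enone arms (C2=C3 and C5=C6, carbonyl at C4) are enantiotopic. A tartrate-controlled nucleophilic epoxidation of the achiral dienone 4 (4-silyloxy-4-silyloxymethyl) oxidises only the C5=C6 arm, on the face opposite the C1 silyloxy group, and so makes C1, C5 and C6 stereogenic in one operation. The rest is substrate relay: osmylation of C2=C3, Wharton transposition to the C6 allylic alcohol, and closure of the C1 oxygen onto C6 with inversion.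

Key step: step 4

Locants in all names are those of the target carbocycle, not IUPAC locants: C1 bears C7 and the tertiary oxygen, C4 is the dienone carbonyl carbon, C2/C3 become the diol, C5/C6 are epoxidised. TBS = tert-butyldimethylsilyl, TES = triethylsilyl. CIP descriptors at C1 and C3 change along the route only because substituent priorities change; the only configuration that is altered is C6 in step 9.

The diisopropyl tartrate enantiomer is chosen to direct the peroxide to the C5=C6 arm as drawn.

Design choices: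
- The C1 oxygen carries TBS, a bulky silyl group that still goes onto a tertiary alcohol easily. It should lie over its own ring face and steer both the epoxidation and the osmylation to the other face.
- All temporary groups are fluoride-labile silyl ethers, so one Bu4NF treatment unmasks the C1 oxygen for ring closure and frees the three hydroxyls.
- The benzoates are introduced last because they would not tolerate hydrazine or alkoxides.

Step 1
Reactants: 1 4-hydroxybenzyl alcohol
Product: 2 4-[(TBS-oxy)methyl]phenol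
Conditions: TBSCl (1.05 equiv), imidazole, DMF, 0 °C
Reagents that add atoms: tert-butyldimethylsilyl chloride, CC(C)(C)[Si](C)(C)Cl
Why: Silylation of an alcohol with a silyl chloride and imidazole is faster at the primary benzylic hydroxyl than at the less nucleophilic phenol with one equivalent of reagent at 0 °C; no stereocentre is involved.

Step 2
Reactants: 2 4-[(TBS-oxy)methyl]phenol
Product: 3 1-hydroxy-1-[(TBS-oxy)methyl]cyclohexa-2,5-dien-4-one
Conditions: PhI(OAc)2, MeCN/H2O (4:1), 0 °C
Reagents that add atoms: water, O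
Why: Oxidative dearomatisation of a para-alkylphenol by trivalent iodine with capture of water at the para carbon is the standard entry to para-quinols, and the product is achiral because a mirror plane passes through C1 and C4.

Step 3
Reactants: 3 1-hydroxy-1-[(TBS-oxy)methyl]cyclohexa-2,5-dien-4-one
Product: 4 1-(TBS-oxy)-1-[(TBS-oxy)methyl]cyclohexa-2,5-dien-4-one
Conditions: TBSOTf, 2,6-lutidine, CH2Cl2, −78 → 0 °C
Reagents that add atoms: tert-butyldimethylsilyl triflate, CC(C)(C)[Si](C)(C)OS(=O)(=O)C(F)(F)F
Why: Silyl triflate with 2,6-lutidine silylates hindered tertiary alcohols under non-nucleophilic conditions that leave the dienone untouched, and the compound stays achiral.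

Step 4
Reactants: 4 1-(TBS-oxy)-1-[(TBS-oxy)methyl]cyclohexa-2,5-dien-4-one; 5 trityl hydroperoxide
Product: 7 (1S,5S,6R)-1-(TBS-oxy)-1-[(TBS-oxy)methyl]-5,6-epoxycyclohex-2-en-4-one (oxirane on the face of C7), via C6 trityldioxy sodium dienolate 6 (not isolated)
Conditions: Ph3COOH (1.2 equiv), NaN(SiMe3)2 (1.1 equiv), DIPT (1.3 equiv, enantiomer giving (1S,5S,6R)-7), 4 Å MS, toluene, −50 °C
Reagents that add atoms: trityl hydroperoxide, OOC(c1ccccc1)(c1ccccc1)c1ccccc1
Why: Ph3COONa, held in a chiral sodium tartrate aggregate that also binds the dienone carbonyl, adds in conjugate fashion to C6 of one enone arm to give dienolate 6, whose C5 then attacks the proximal peroxide oxygen and expels trityloxide (Weitz–Scheffer mechanism). The closest known reaction type is the tartrate-mediated nucleophilic epoxidation of quinone monoketals, which are 4,4-disubstituted cyclohexa-2,5-dienones like 4. The only ring formed, the oxirane C5–O–C6, closes in a 3-exo-tet mode and is necessarily cis-fused. The configuration at C5 and C6 follows from the face of attack, which should be the one opposite the C1 TBS-oxy group because that group lies over its own face and its oxygen repels the incoming peroxide anion; C1 becomes stereogenic through the choice of arm, which is made by the chiral tartrate–peroxide aggregate. The step needs arm selectivity, anti face selectivity and mono-epoxidation: the first rests on the reagent, the second on the bulky O-silyl group of 4, and the third on keeping the peroxide near one equivalent at low temperature.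

Step 5
Reactants: 7 (1S,5S,6R)-1-(TBS-oxy)-1-[(TBS-oxy)methyl]-5,6-epoxycyclohex-2-en-4-one
Product: 8 (1R,2S,3R,5S,6R)-1-(TBS-oxy)-1-[(TBS-oxy)methyl]-5,6-epoxy-2,3-dihydroxycyclohexan-4-one (both hydroxyls on the face of C7)
Conditions: OsO4 (5 mol %), NMO, citric acid, t-BuOH/H2O (1:1), rt
Reagents that add atoms: N-methylmorpholine N-oxide, C[N+]1([O-])CCOCC1; water, O
Why: Upjohn cis-dihydroxylation adds both oxygens suprafacially to the remaining enone C2=C3 from the face opposite the C1 TBS-oxy group (the usual anti sense for osmylation next to an allylic oxygen, reinforced by the silyl group over that face), so O2 and O3 should end up cis to each other and to C7, while citric acid keeps the catalyst turning over on the electron-poor alkene.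

Step 6
Reactants: 8 (1R,2S,3R,5S,6R)-1-(TBS-oxy)-1-[(TBS-oxy)methyl]-5,6-epoxy-2,3-dihydroxycyclohexan-4-one
Product: 9 (1S,2S,3R,5S,6R)-1-(TBS-oxy)-1-[(TBS-oxy)methyl]-5,6-epoxy-2,3-bis(TES-oxy)cyclohexan-4-one
Conditions: TESOTf, 2,6-lutidine, CH2Cl2, −78 → −20 °C
Reagents that add atoms: triethylsilyl triflate, CC[Si](CC)(CC)OS(=O)(=O)C(F)(F)F
Why: Silyl triflate silylation caps both the accessible alpha-ketol hydroxyl at C3 and the hindered C2 hydroxyl without the basic conditions that could trigger retro-aldol cleavage, and no stereocentre is touched.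

Step 7
Reactants: 9 (1S,2S,3R,5S,6R)-1-(TBS-oxy)-1-[(TBS-oxy)methyl]-5,6-epoxy-2,3-bis(TES-oxy)cyclohexan-4-one
Product: 12 (1S,2S,3S,6R)-1-(TBS-oxy)-1-[(TBS-oxy)methyl]-2,3-bis(TES-oxy)cyclohex-4-en-6-ol, via epoxy hydrazone 10 (not isolated), via alkenyl diazene 11 (not isolated)
Conditions: N2H4·H2O, AcOH (cat.), MeOH, 0 °C → rt
Reagents that add atoms: none
Why: In the Wharton transposition hydrazone 10 opens the adjacent oxirane to alkenyl diazene 11, which loses N2 to leave the C4=C5 alkene and the C6 alcohol; the C6–O bond is never broken, so C6 keeps the configuration set in step 4.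

Step 8
Reactants: 12 (1S,2S,3S,6R)-1-(TBS-oxy)-1-[(TBS-oxy)methyl]-2,3-bis(TES-oxy)cyclohex-4-en-6-ol
Product: 13 (1R,2S,3S,6R)-1-(TBS-oxy)-1-[(TBS-oxy)methyl]-2,3-bis(TES-oxy)cyclohex-4-en-6-yl methanesulfonate
Conditions: MsCl, Et3N, CH2Cl2, −20 → 0 °C; used crude
Reagents that add atoms: methanesulfonyl chloride, CS(=O)(=O)Cl
Why: Sulfonylation through sulfene activates even a hindered secondary alcohol with retention at C6, and the quaternary C1 next to C6 shields the allylic mesylate from intermolecular displacement.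

Step 9
Reactants: 13 (1R,2S,3S,6R)-1-(TBS-oxy)-1-[(TBS-oxy)methyl]-2,3-bis(TES-oxy)cyclohex-4-en-6-yl methanesulfonate
Product: 15 (1R,2S,3S,6S)-1,6-epoxy-1-(hydroxymethyl)cyclohex-4-ene-2,3-diol, via tetrol mesylate 14 (not isolated)
Conditions: Bu4NF (5 equiv), THF, 0 °C → rt; NH4Cl quench
Reagents that add atoms: none
Why: Fluoride desilylation frees the C1 oxygen (drawn as 14), which is anti to the C6 mesylate and displaces it by intramolecular SN2 (3-exo-tet, inversion at C6) to give the vinyl oxirane while the same reagent removes the other silyl ethers; the C7 and C2 oxygens lie on the face of the leaving group and cannot reach the back side of C6, and a Payne migration would require SN2 at the fully substituted C1.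

Step 10
Reactants: 15 (1R,2S,3S,6S)-1,6-epoxy-1-(hydroxymethyl)cyclohex-4-ene-2,3-diol; 16 benzoyl chloride
Product: 18 (1R,2S,3S,6S)-3-benzoyloxy-1-(benzoyloxymethyl)-1,6-epoxycyclohex-4-en-2-ol, via C7 monobenzoate 17 (not isolated)
Conditions: BzCl (2.1 equiv), pyridine, CH2Cl2, −40 → 0 °C
Reagents that add atoms: benzoyl chloride, O=C(Cl)c1ccccc1
Why: In this sterically controlled acylation the primary C7 hydroxyl should react first (17) and the allylic C3 hydroxyl second, whereas the C2 hydroxyl, flanked by the quaternary C1 and the new C3 benzoate, should stay free at low temperature with only a slight excess of acid chloride.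

Compound list
1 | 4-hydroxybenzyl alcohol | OCc1ccc(O)cc1 | starting material
2 | 4-[(TBS-oxy)methyl]phenol | CC(C)(C)[Si](C)(C)OCc1ccc(O)cc1 | intermediate
3 | 1-hydroxy-1-[(TBS-oxy)methyl]cyclohexa-2,5-dien-4-one (achiral para-quinol) | O=C1C=CC(O)(CO[Si](C)(C)C(C)(C)C)C=C1 | intermediate
4 | 1-(TBS-oxy)-1-[(TBS-oxy)methyl]cyclohexa-2,5-dien-4-one (achiral precursor of the key step) | O=C1C=CC(CO[Si](C)(C)C(C)(C)C)(O[Si](C)(C)C(C)(C)C)C=C1 | intermediate
5 | trityl hydroperoxide | OOC(c1ccccc1)(c1ccccc1)c1ccccc1 | starting material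
6 | sodium (1S,6R)-dienolate of 4 carrying a trityldioxy group at C6, anti to the C1 TBS-oxy group (not isolated) | [Na+].[O-]C1=C[C@@H](OOC(c2ccccc2)(c2ccccc2)c2ccccc2)[C@](CO[Si](C)(C)C(C)(C)C)(O[Si](C)(C)C(C)(C)C)C=C1 | intermediate
7 | (1S,5S,6R)-1-(TBS-oxy)-1-[(TBS-oxy)methyl]-5,6-epoxycyclohex-2-en-4-one (product of the key step; oxirane anti to the C1 oxygen) | O=C1C=C[C@@](CO[Si](C)(C)C(C)(C)C)(O[Si](C)(C)C(C)(C)C)[C@@H]2O[C@H]12 | intermediate
8 | (1R,2S,3R,5S,6R)-1-(TBS-oxy)-1-[(TBS-oxy)methyl]-5,6-epoxy-2,3-dihydroxycyclohexan-4-one | O=C1[C@H](O)[C@H](O)[C@@](CO[Si](C)(C)C(C)(C)C)(O[Si](C)(C)C(C)(C)C)[C@@H]2O[C@H]12 | intermediate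
9 | (1S,2S,3R,5S,6R)-1-(TBS-oxy)-1-[(TBS-oxy)methyl]-5,6-epoxy-2,3-bis(TES-oxy)cyclohexan-4-one | O=C1[C@H](O[Si](CC)(CC)CC)[C@H](O[Si](CC)(CC)CC)[C@@](CO[Si](C)(C)C(C)(C)C)(O[Si](C)(C)C(C)(C)C)[C@@H]2O[C@H]12 | intermediate
10 | C4 hydrazone of 9 (not isolated) | NN=C1[C@H](O[Si](CC)(CC)CC)[C@H](O[Si](CC)(CC)CC)[C@@](CO[Si](C)(C)C(C)(C)C)(O[Si](C)(C)C(C)(C)C)[C@@H]2O[C@H]12 | intermediate
11 | C4 diazenyl cyclohex-4-en-6-ol formed by oxirane opening of 10 (not isolated) | N=NC1=C[C@@H](O)[C@](CO[Si](C)(C)C(C)(C)C)(O[Si](C)(C)C(C)(C)C)[C@@H](O[Si](CC)(CC)CC)[C@H]1O[Si](CC)(CC)CC | intermediate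
12 | (1S,2S,3S,6R)-1-(TBS-oxy)-1-[(TBS-oxy)methyl]-2,3-bis(TES-oxy)cyclohex-4-en-6-ol | C1=C[C@@H](O)[C@](CO[Si](C)(C)C(C)(C)C)(O[Si](C)(C)C(C)(C)C)[C@@H](O[Si](CC)(CC)CC)[C@H]1O[Si](CC)(CC)CC | intermediate
13 | (1R,2S,3S,6R)-6-methanesulfonate of 12 | C1=C[C@@H](OS(C)(=O)=O)[C@](CO)(O)[C@@H](O)[C@H]1O with all four silyl groups in place: C1=C[C@@H](OS(C)(=O)=O)[C@](CO[Si](C)(C)C(C)(C)C)(O[Si](C)(C)C(C)(C)C)[C@@H](O[Si](CC)(CC)CC)[C@H]1O[Si](CC)(CC)CC | intermediate
14 | (1R,2S,3S,6R)-1-(hydroxymethyl)-6-(methanesulfonyloxy)cyclohex-4-ene-1,2,3-triol, the desilylated form of 13 whose C1 oxygen closes the ring (not isolated) | C1=C[C@@H](OS(C)(=O)=O)[C@](CO)(O)[C@@H](O)[C@H]1O | intermediate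
15 | (1R,2S,3S,6S)-1,6-epoxy-1-(hydroxymethyl)cyclohex-4-ene-2,3-diol | OC[C@]12O[C@H]1C=C[C@H](O)[C@@H]2O | intermediate
16 | benzoyl chloride | O=C(Cl)c1ccccc1 | starting material
17 | (1R,2S,3S,6S)-1-(benzoyloxymethyl)-1,6-epoxycyclohex-4-ene-2,3-diol (not isolated) | O=C(OC[C@]12O[C@H]1C=C[C@H](O)[C@@H]2O)c1ccccc1 | intermediate
18 | (1R,2S,3S,6S)-3-benzoyloxy-1-(benzoyloxymethyl)-1,6-epoxycyclohex-4-en-2-ol | O=C(OC[C@]12O[C@H]1C=C[C@H](OC(=O)c1ccccc1)[C@@H]2O)c1ccccc1 | target

For compound 13 the SMILES that applies is the second one on its line (the fully silylated mesylate).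

Total step count: 10
Longest linear sequence: 10 steps, from 1 to 18

Steps most likely to fail

1. Step 4. The chiral aggregate may discriminate the two enantiotopic arms only weakly, the anti face preference may be incomplete, or the product may be epoxidised a second time. Fallback by resolution instead of asymmetric induction: from 4, a racemic but anti-selective Weitz–Scheffer epoxidation (t-BuOOH, DBU, CH2Cl2, 0 °C) should give the racemic epoxy enone F1. Preparative chromatography on a chiral stationary phase (amylose tris(3,5-dimethylphenylcarbamate)) then separates the enantiomers, and the route is rejoined at 7.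

2. Step 5. Osmylation may occur on the wrong face (syn to the C1 oxygen), or the electron-poor alkene may react sluggishly. Fallback by intramolecular direction from C7, which lies on the face that must be hydroxylated:
   - From 7, buffered HF·pyridine (pyridine, THF, 0 °C) removes only the primary TBS group and should give the primary alcohol F2.
   - Hydroxyl-directed dihydroxylation (stoichiometric OsO4 with TMEDA, CH2Cl2, −78 °C, then aqueous Na2SO3) delivers the reagent by hydrogen bonding from the C7 hydroxyl and should give the triol F3.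
   - Selective silylation of the primary hydroxyl (TBSCl, imidazole, CH2Cl2, 0 °C) returns to the route at 8.

3. Step 10. Acylation may not distinguish the C3 from the C2 hydroxyl, over-benzoylation may occur, or a benzoyl group may migrate between O3 and O2. Fallback by a tether that fixes the regiochemistry through ring size:
   - From 15, 1,3-dichloro-1,1,3,3-tetraisopropyldisiloxane in pyridine at 0 °C should start at the primary O7 and close onto the cis, 1,3-related O2 (eight-membered ring, the mode used for 3',5'-protection of nucleosides) to give the bridged disiloxane F4, in which only the C3 hydroxyl is free.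
   - Exhaustive benzoylation (BzCl, DMAP, pyridine) gives its 3-benzoate F5.
   - Buffered fluoride (Et3N·3HF, THF, rt) releases the 3-O-benzoyl diol F6.
   - Benzoylation of the primary hydroxyl in preference to the hindered C2 hydroxyl (BzCl 1.05 equiv, 2,4,6-collidine, CH2Cl2, −78 °C) arrives at 18.

Further compounds
F1 | step 4 | racemic 1-(TBS-oxy)-1-[(TBS-oxy)methyl]-5,6-epoxycyclohex-2-en-4-one (oxirane anti to the C1 oxygen; 1:1 mixture of 7 and its enantiomer) | O=C1C=C[C@@](CO[Si](C)(C)C(C)(C)C)(O[Si](C)(C)C(C)(C)C)[C@@H]2O[C@H]12.O=C1C=C[C@](CO[Si](C)(C)C(C)(C)C)(O[Si](C)(C)C(C)(C)C)[C@H]2O[C@@H]12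
F2 | step 5 | (1S,5S,6R)-1-(TBS-oxy)-1-(hydroxymethyl)-5,6-epoxycyclohex-2-en-4-one | O=C1C=C[C@@](CO)(O[Si](C)(C)C(C)(C)C)[C@@H]2O[C@H]12
F3 | step 5 | (1R,2S,3R,5S,6R)-1-(TBS-oxy)-1-(hydroxymethyl)-5,6-epoxy-2,3-dihydroxycyclohexan-4-one | O=C1[C@H](O)[C@H](O)[C@@](CO)(O[Si](C)(C)C(C)(C)C)[C@@H]2O[C@H]12
F4 | step 10 | 2,7-O-(1,1,3,3-tetraisopropyldisiloxane-1,3-diyl) derivative of 15 | CC(C)[Si]3(C(C)C)O[Si](C(C)C)(C(C)C)OC[C@]12O[C@H]1C=C[C@H](O)[C@@H]2O3
F5 | step 10 | 3-O-benzoate of F4 | CC(C)[Si]3(C(C)C)O[Si](C(C)C)(C(C)C)OC[C@]12O[C@H]1C=C[C@H](OC(=O)c4ccccc4)[C@@H]2O3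
F6 | step 10 | (1R,2S,3S,6S)-3-benzoyloxy-1,6-epoxy-1-(hydroxymethyl)cyclohex-4-en-2-ol | OC[C@]12O[C@H]1C=C[C@H](OC(=O)c3ccccc3)[C@@H]2O
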